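## Structural features

The target is an unsymmetrical dimer built on a 2,2'-dihydroxy-3,3'-dimethoxybiphenyl core, whose rings C and D are two vanillin-derived arenes joined C5–C5'. Ring C carries an olivil-type tetrahydrofuran in which C2 (aryl), C3 (CH2OH) and C4 (tertiary OH plus a 3-hydroxy-4-methoxybenzyl group) are contiguous stereocentres of 2S,3R,4S configuration, the aryl group being trans to CH2OH and CH2OH cis to the benzyl group. Ring D carries a cycloolivil-type 1-aryltetralin in which C1' (bonded to ring D), C2' (CH2OH) and C3' (OH and CH2OH) are contiguous and all S, with the aryl group trans to the C2' CH2OH and the two CH2OH groups trans. The fused arene of the tetralin is a vanillyl unit (7'-OH, 6'-OMe) whereas the benzyl group on the tetrahydrofuran is the regioisomeric isovanillyl unit, and the two stereotriads are insulated from each other by the biaryl, so the halves cannot come from one bidirectional sequence and each needs its own source of absolute configuration. Fragile points are the four electron-rich phenols, the two tertiary carbinols and above all the benzylic C2–O1 ether, which ionises in acid and is then captured by the neighbouring arene (tetrahydrofuran-to-tetralin ring switch). The real difficulty is to differentiate two identical positions of a symmetrical biaryl, to set C4 and C3' as fully substituted carbinols, and to close the tetralin through a ring D benzylic cation while the ionisable ring C tetrahydrofuran is already in place. The key step exploits the C3–C4 bond between a carbon bearing CH2OH (C3) and a carbon bearing an arylmethyl group (C4), which is the pattern left when a radical flanked by a CH2O–titanium group adds 5-exo to an aryl-capped propargyl ether.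

## Logic of the disconnections

33 ⇒ 32. Cut: five O–CH2Ph bonds (four phenolic, one on the C3 hydroxymethyl). Hydrogenolysis is the only neutral global unmasking that the acid-labile C2–O1 bond tolerates. Gain: one inert mask for the whole route. Demand: debenzylation must be finished before the ring-bound benzylic C2–O1 bond is attacked.

32 ⇒ 30 (through 31). Cut: C1'–C8a'. C1' is benzylic and para to a ring D oxygen, and C8a' is para to a methoxy group, so this is a natural cation/arene pair. Gain: the tetralin becomes an open chain in which only C2' and C3' must be set, C1' following from C2'. Demand: the cation must form on ring D only, and every hydroxyl that could trap it as a second tetrahydrofuran must be masked; acetates do both.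

30 ⇒ 29 ⇒ 28. Cut: three acetyl C–O bonds, then the oxidation level of the two CH2OH carbons and the C1'–O bond, which are gathered in a γ-lactone acid. Gain: a five-membered ring that can control C3'. Demand: the hydride reduction must leave ethers and tertiary alcohols alone.

28 ⇒ 27 ⇒ 24 + 26. Cut: C3'–O, then C3'–C4'. Both are enolate bonds at the lactone α-carbon. The order (carbon first, oxygen second) lets each electrophile enter anti to the C2' carboxylate, which gives OH trans and arylmethyl cis to it, as the target requires. Gain: the vanillyl ring arrives as a simple benzylic bromide. Demand: enolisation at C3' and not at C2' (secured by the carboxylate), and facial selectivity twice.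

24 ⇒ 23 ⇒ 18 + 21. Cut: C1'–C2' (aldol) and the lactone O–C(=O) bond. The ring D aldehyde is the only handle, and an auxiliary-controlled aldol sets C2' absolutely, independently of ring C. Gain: C2', C3' and both CH2OH carbons come from a succinate unit. Demand: reagent control must dominate; any minor enantiomer carried from the resolution becomes a separable diastereomer here.

18 ⇒ 17 ⇒ 15 (through 16). Cut: the acetal, then C4–O and the benzylic C–H (formal hydration of the exocyclic alkene). Epoxidation anti to the C3 substituent followed by hydride opening at the benzylic carbon sets C4. Gain: the quaternary carbinol comes from the sp2 carbon that the key step leaves. Demand: facial selectivity and survival of an acid-sensitive epoxide.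

15 ⇒ 14 ⇒ 13. Cut: the benzyl ether, then C3–C4 (key step). Gain: one ring, one C–C bond and one stereocentre in a single step, from a precursor with only C2 stereodefined. Demand: 5-exo closure faster than reduction of the radical. The ring D aldehyde is kept as a dioxolane because a free aryl aldehyde would undergo pinacol coupling, and either oxirane epimer of 13 may be used.

13 ⇒ 7 + 12. Cut: the O–CH2 propargyl bond. Gain: convergent union of the biaryl and the isovanillyl unit. Demand: etherification without epoxide migration.

7 ⇒ 6 ⇒ 4 + 5. Cut: the oxirane C–O bonds (resolution by epoxidation), then the C2–vinyl bond. Gain: C2 is set by a catalytic resolution. Demand: the D-(−)-tartrate system must be used, because it converts the (S)-alcohol into the erythro epoxy alcohol whose carbinol centre is R (the L-(+)-tartrate would give the enantiomer).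

4 ⇒ 3 ⇒ 2 ⇒ 1. Cut: one acetal, two benzyl ethers, and the C5–C5' biaryl bond. Gain: the whole core from two molecules of one cheap aldehyde. Demand: a statistical mono-protection with recycling.

12 ⇒ 11 ⇒ 9 + 10, 9 ⇒ 8; 21 ⇒ 19 + 20; 26 ⇒ 25. Cut: C–Br, aryl–alkyne and O–benzyl bonds; the N–acyl bond; a C–Br bond. All are standard fragment preparations.

## Other disconnections considered

Alternative 1: Acid ring-switch.
- Cut: C1'–C8a', traced back to the C1'–O bond of a second tetrahydrofuran on ring D, in bis-tetrahydrofuran A2.
- Forward key step: trifluoroacetic acid ionises that ether and the vanillyl ring closes on the cation, giving bis-pivalate A1 while the ring C ether stays closed.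
- In its favour: the ring D triad would come from the same radical cyclisation, epoxidation and hydride sequence as ring C, so C2' and C3' are transferred intact and no enolate chemistry is needed. The pivalate/free-phenol pattern is a built-in electronic switch: only the ring D ether, para to a free phenol, ionises easily, and only the unacylated vanillyl ring is nucleophilic.
- Against it here: A2 needs two different benzyl units and two different phenol masks on a biaryl that starts symmetrical. The second tetrahydrofuran must be built on a late intermediate, where the resolution acts on a diastereomer mixture and discards half of it. The pivalates must later be removed by base from an oxidation-prone polyphenol.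
- Comparison: structurally it is the equal of the chosen plan (same bond, same cation as step 22). Mechanistically it is the better on chemoselectivity of the cationic step, which in the chosen plan rests only on a leaving-group difference. It is the equal on C1' and arguably the better on C3'. In step economy the chosen plan should be equal or slightly shorter and should waste less advanced material.

Alternative 2: Benzocyclobutene opening and o-quinodimethane Diels–Alder.
- Cut: C1'–C2' and C3'–C4'.
- Forward key step: thermolysis of benzocyclobutene A4 opens it to the (E)-aryl o-quinodimethane, which adds acetoxyfumarate A5 to give cycloadduct A3.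
- In its favour: two C–C bonds and all three tetralin stereocentres form in one acid-free step. The C3' oxygen comes in with the dienophile, and the trans-diester relationship is stereospecific. The tetralin is made before any tetrahydrofuran exists, so the chemoselectivity question of step 22 does not arise; on this point it is the better.
- Against it here: absolute configuration depends on lactate esters remote from the forming bonds. The regiochemistry of an unsymmetrical, donor-substituted dienophile and the endo/exo choice must both fall the right way. A4 needs its own multi-step synthesis carrying the whole biaryl, and the titanocene sequence must afterwards run on a tetralin bearing three oxygen functions.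
- Comparison: structurally it is more convergent (better). Mechanistically a pericyclic step is the equal or better for relative configuration but weaker for absolute control than the auxiliary aldol. Step economy is expected to be about equal, since the benzocyclobutene costs what the cycloaddition saves.

Alternative 3: Anodic quinone methide cycloetherification.
- Cut: O1–C2 of the tetrahydrofuran.
- Forward key step: anodic oxidation of the single free phenol of open-chain phenol A7 (2,6-lutidine buffer) gives the para-quinone methide at C2, which the C5 hydroxyl captures to give tri-O-benzyl ether A6.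
- In its favour: the acid-sensitive ring is closed last under buffered conditions, after the tetralin is complete; this is the better for avoiding Lewis acid near the tetrahydrofuran. Site selectivity follows from the one free phenol. Five-membered closure onto a planar quinone methide should give the 2,3-trans ring, the equal of the radical step.
- Against it here: the step forms no C–C bond, so C3 and C4 must be set in an open chain without a ring to bias them. The aldehyde handle on ring C must become a CH2 group. The electron-rich biaryl phenol can be oxidised further, and the electrolyte can compete as nucleophile. One free phenol among three benzyl ethers again demands differentiated protection of the biaryl.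
- Comparison: structurally it is less simplifying than the chosen key step (ring only, versus ring, bond and stereocentre). Mechanistically it is a two-electron oxidation against a one-electron reduction, each mild. It is likely longer because the acyclic triad needs separate asymmetric chemistry.

Key step: step 10

Remark: 14 may form as a mixture of benzylidene isomers; the E isomer is written, and both isomers converge on 17 because the exocyclic carbon becomes CH2. Compounds 7 and 13 are written with the oxirane configuration that the erythro-selective resolution delivers (S at the oxirane carbon beside an R carbinol); this centre is erased in step 10. Compounds 19, 20 and 25 are taken as purchasable.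

Naming: BP = 6,6'-bis(benzyloxy)-5,5'-dimethoxybiphenyl, ring C substituent at position 3, ring D substituent at position 3'. THF* = the ring C unit of 17 bonded through C2, (2S,3R,4S)-3-[(benzyloxy)methyl]-4-{[3-(benzyloxy)-4-methoxyphenyl]methyl}-4-hydroxyoxolan-2-yl. Locants C2–C5 and C1'–C4' follow the target.

## Steps

Step 1
Reactants: 1 vanillin (two molecules)
Product: 2 dehydrodivanillin
Conditions: FeSO4·7H2O (cat.), Na2S2O8, H2O, 90 °C
Reagents that add atoms: vanillin (second molecule of 1), COc1cc(C=O)ccc1O
Why: Oxidative phenol coupling of two molecules of 1; the vanillin phenoxyl radical dimerises at C5, the only free position ortho to the hydroxyl, and the sparingly soluble dimer should leave solution before further oxidation.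

Step 2
Reactants: 2 dehydrodivanillin
Product: 3 6,6'-bis(benzyloxy)-5,5'-dimethoxybiphenyl-3,3'-dicarbaldehyde
Conditions: BnBr, K2CO3, DMF, 70 °C
Reagents that add atoms: benzyl bromide, BrCc1ccccc1
Why: Williamson ether synthesis on both phenoxides; benzyl ethers survive the Grignard reagent, hydrides, strong bases and trivalent titanium used later and leave together at the end.

Step 3
Reactants: 3 dibenzyl dialdehyde
Product: 4 6,6'-bis(benzyloxy)-3'-(1,3-dioxolan-2-yl)-5,5'-dimethoxybiphenyl-3-carbaldehyde
Conditions: ethylene glycol (1 equiv), p-TsOH·H2O (cat.), toluene, reflux, Dean–Stark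
Reagents that add atoms: ethylene glycol, OCCO
Why: Acid-catalysed acetalisation with one equivalent of diol gives a statistical mixture from which the mono-acetal is separated, 3 and the bis-acetal being recycled; this desymmetrises the biaryl and masks the ring D aldehyde for step 10.

Step 4
Reactants: 4 mono-dioxolane aldehyde, 5 vinylmagnesium bromide
Product: 6 rac-1-[3'-(1,3-dioxolan-2-yl)-BP-3-yl]prop-2-en-1-ol
Conditions: THF, −78 → 0 °C; aq. NH4Cl
Reagents that add atoms: none
Why: Grignard 1,2-addition to the aryl aldehyde; the acetal and benzyl ethers are inert, and the carbinol centre forms racemic and is resolved in step 5.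

Step 5
Reactants: 6 racemic allylic alcohol
Product: 7 (R)-[3'-(1,3-dioxolan-2-yl)-BP-3-yl][(2S)-oxiran-2-yl]methanol (erythro)
Conditions: Ti(OiPr)4 (cat.), D-(−)-DIPT, t-BuOOH (0.45 equiv), 4 Å MS, CH2Cl2, −20 °C
Reagents that add atoms: tert-butyl hydroperoxide, CC(C)(C)OO
Why: Sharpless kinetic resolution; with the D-(−)-tartrate the (S)-enantiomer of 6 is epoxidised fast to the erythro epoxy alcohol, whose carbinol centre (R only because the priorities change) is the future C2. Stopping short of half conversion should give 7 in high enantiomeric purity; unreacted (R)-6 is separated, and the oxirane configuration is irrelevant later.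

Step 6
Reactants: 8 5-bromo-2-methoxyphenol
Product: 9 2-(benzyloxy)-4-bromo-1-methoxybenzene
Conditions: BnBr, K2CO3, acetone, reflux
Reagents that add atoms: benzyl bromide, BrCc1ccccc1
Why: Williamson ether synthesis; the phenol is masked with the same group as the biaryl phenols.

Step 7
Reactants: 9 aryl bromide, 10 propargyl alcohol
Product: 11 3-[3-(benzyloxy)-4-methoxyphenyl]prop-2-yn-1-ol
Conditions: Pd(PPh3)2Cl2, CuI, Et3N, 70 °C
Reagents that add atoms: none
Why: Sonogashira coupling of the aryl bromide with the terminal alkyne through zerovalent palladium and a copper acetylide; the free propargylic hydroxyl is tolerated.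

Step 8
Reactants: 11 arylpropargyl alcohol
Product: 12 2-(benzyloxy)-4-(3-bromoprop-1-yn-1-yl)-1-methoxybenzene
Conditions: CBr4, PPh3, CH2Cl2, 0 °C
Reagents that add atoms: carbon tetrabromide, BrC(Br)(Br)Br
Why: Appel bromination of the primary propargylic alcohol under neutral conditions, which avoids allene formation; the bromide is used fresh.

Step 9
Reactants: 7 epoxy alcohol, 12 propargylic bromide
Product: 13 2-(benzyloxy)-1-methoxy-4-{3-[(R)-[3'-(1,3-dioxolan-2-yl)-BP-3-yl][(2S)-oxiran-2-yl]methoxy]prop-1-yn-1-yl}benzene
Conditions: NaH, Bu4NI (cat.), THF, 0 °C → rt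
Reagents that add atoms: none
Why: Williamson etherification of the sodium alkoxide of 7 with a reactive propargylic bromide; C2 is not touched, and an aprotic medium, low temperature and a fast electrophile should keep the alkoxide from undergoing Payne rearrangement.

Step 10
Reactants: 13 epoxy propargyl ether
Product: 14 [(2S,3R,4E)-4-{[3-(benzyloxy)-4-methoxyphenyl]methylidene}-2-[3'-(1,3-dioxolan-2-yl)-BP-3-yl]oxolan-3-yl]methanol (2,3-trans)
Conditions: Cp2TiCl2, Zn dust, THF, rt (Cp2TiCl solution added slowly to 13); aq. NaH2PO4
Reagents that add atoms: none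
Why: Cp2TiCl (trivalent titanium, made from Cp2TiCl2 and Zn) transfers one electron to the oxirane of 13, whose C–O bond at the more substituted carbon breaks to give the secondary C3 radical carrying a CH2O–titanium group. This radical adds 5-exo-dig to the aryl-capped alkyne, forming C3–C4 and closing the tetrahydrofuran; the α-aryl vinyl radical is quenched by hydrogen abstraction from THF or by a second trivalent titanium and protonolysis, and work-up frees the primary alcohol. The closest known reaction type is the Cp2TiCl-mediated epoxide-opening radical cyclisation onto alkynes that gives 3-hydroxymethyl-4-alkylidene tetrahydrofurans. C3 is the only new stereocentre: in the chair-like transition state of the 5-exo closure the C2 aryl group sits pseudo-equatorial, so C3 should form trans to it (2S,3R), and because the oxirane carbon becomes a planar radical either epoxide epimer converges on the same product. The step needs regioselective opening (secured by the terminal epoxide, secondary versus primary radical), cyclisation faster than capture of the C3 radical by a second titanium (secured by slow addition, which keeps the reagent dilute, and by the aryl group, which stabilises the vinyl radical), and chemoselectivity (the ring D aldehyde is a dioxolane because a free aryl aldehyde would undergo pinacol coupling; benzyl ethers and the benzylic ether at C2 are inert). The benzylidene geometry is not controlled and need not be, since the exocyclic carbon becomes CH2 in step 12.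

Step 11
Reactants: 14 tetrahydrofuran alcohol
Product: 15 (2S,3R,4E)-3-[(benzyloxy)methyl]-4-{[3-(benzyloxy)-4-methoxyphenyl]methylidene}-2-[3'-(1,3-dioxolan-2-yl)-BP-3-yl]oxolane
Conditions: NaH, BnBr, Bu4NI (cat.), THF, 0 °C → rt
Reagents that add atoms: benzyl bromide, BrCc1ccccc1
Why: Williamson benzylation of the primary alcohol; capping the hydroxyl removes any hydrogen-bond direction of the epoxidation and adds bulk on the C3 face, and the ether leaves with the aryl benzyl ethers at the end.

Step 12
Reactants: 15 benzylidene tetrahydrofuran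
Product: 17 (2S,3R,4S)-3-[(benzyloxy)methyl]-4-{[3-(benzyloxy)-4-methoxyphenyl]methyl}-2-[3'-(1,3-dioxolan-2-yl)-BP-3-yl]oxolan-4-ol, via spiro-epoxide 16 (not isolated)
Conditions: DMDO, acetone/CH2Cl2, −20 °C; concentrate; LiAlH4, THF, 0 °C → rt
Reagents that add atoms: dimethyldioxirane, CC1(C)OO1
Why: Neutral epoxidation of the electron-rich trisubstituted alkene should occur on the ring face opposite the C3 benzyloxymethyl group, and SN2 hydride opening of the acid-sensitive epoxide at its benzylic, less substituted carbon then leaves the tertiary hydroxyl at C4 trans to the C3 substituent (C4 S). Either alkene isomer gives the same C4.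

Step 13
Reactants: 17 tertiary alcohol
Product: 18 3-(THF*)-BP-3'-carbaldehyde
Conditions: PPTS, acetone/H2O, 50 °C
Reagents that add atoms: water, O
Why: Mild acid-catalysed acetal hydrolysis; the conditions are too weak to ionise the 2-aryl tetrahydrofuran or the tertiary alcohol.

Step 14
Reactants: 19 (S)-4-benzyl-1,3-oxazolidin-2-one, 20 methyl 4-chloro-4-oxobutanoate
Product: 21 methyl 4-[(4S)-4-benzyl-2-oxo-1,3-oxazolidin-3-yl]-4-oxobutanoate
Conditions: n-BuLi, THF, −78 °C; then 20
Reagents that add atoms: none
Why: N-acylation of the lithiated oxazolidinone with the acid chloride, the standard preparation of an Evans imide.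

Step 15
Reactants: 18 ring D aldehyde, 21 succinyl imide
Product: 23 (4S)-4-benzyl-3-{[(2S,3S)-5-oxo-2-[3-(THF*)-BP-3'-yl]oxolan-3-yl]carbonyl}-1,3-oxazolidin-2-one (2,3-trans lactone), via open syn-aldol adduct 22 (not isolated)
Conditions: 21, Bu2BOTf, iPr2NEt, CH2Cl2, −78 → 0 °C; 18, −78 → 0 °C; pH 7 buffer, MeOH, H2O2
Reagents that add atoms: none
Why: Evans syn-aldol reaction of the Z-boron enolate of 21 (the imide α-CH2 is enolised, not the ester) with the aldehyde; the (S)-benzyl auxiliary fixes C2' as S in the adduct. The syn γ-hydroxy methyl ester then lactonises to the trans γ-lactone, and reagent control is expected to override the remote ring C stereocentres.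

Step 16
Reactants: 23 lactone imide
Product: 24 (2S,3S)-5-oxo-2-[3-(THF*)-BP-3'-yl]oxolane-3-carboxylic acid (trans)
Conditions: LiOH, H2O2, THF/H2O, 0 °C; Na2SO3; dil. HCl to pH 3
Reagents that add atoms: hydrogen peroxide, OO
Why: Hydroperoxide cleavage of the imide at its exocyclic carbonyl releases the acid and the recoverable auxiliary; any lactone that opens re-closes on acidification because only the five-membered ring can form.

Step 17
Reactants: 25 [4-(benzyloxy)-3-methoxyphenyl]methanol
Product: 26 1-(benzyloxy)-4-(bromomethyl)-2-methoxybenzene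
Conditions: PBr3, Et2O, 0 °C
Reagents that add atoms: phosphorus tribromide, BrP(Br)Br
Why: Conversion of the benzylic alcohol into the bromide; the reactive bromide is used at once.

Step 18
Reactants: 24 lactone acid, 26 vanillyl bromide
Product: 27 (2S,3S,4S)-4-{[4-(benzyloxy)-3-methoxyphenyl]methyl}-5-oxo-2-[3-(THF*)-BP-3'-yl]oxolane-3-carboxylic acid (all-trans)
Conditions: NaHMDS (3.3 equiv), THF, −78 °C; 26, −78 → −30 °C; dil. HCl
Reagents that add atoms: none
Why: Alkylation of the lactone enolate, generated beside the carboxylate and the ring C alkoxide, with the benzylic bromide; the electrophile should enter anti to the C2' carboxylate as in known α-alkylations of paraconic acids. The carboxylate protects C2' from deprotonation and from β-elimination of the ring oxygen.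

Step 19
Reactants: 27 benzylated lactone acid
Product: 28 (2S,3R,4S)-4-{[4-(benzyloxy)-3-methoxyphenyl]methyl}-4-hydroxy-5-oxo-2-[3-(THF*)-BP-3'-yl]oxolane-3-carboxylic acid
Conditions: KHMDS (3.5 equiv), THF, −78 °C; 2-(benzenesulfonyl)-3-phenyloxaziridine; dil. HCl
Reagents that add atoms: 2-(benzenesulfonyl)-3-phenyloxaziridine, O=S(=O)(c1ccccc1)N1OC1c1ccccc1
Why: Electrophilic hydroxylation of the potassium enolate by the N-sulfonyloxaziridine; oxygen should be delivered anti to the C2' carboxylate, following the known preference of γ-butyrolactone enolates for attack anti to the β-substituent. This places the hydroxyl trans and the arylmethyl group cis to the carboxyl and so sets C3'.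

Step 20
Reactants: 28 hydroxy lactone acid
Product: 29 (1S,2R,3S)-3-{[4-(benzyloxy)-3-methoxyphenyl]methyl}-2-(hydroxymethyl)-1-[3-(THF*)-BP-3'-yl]butane-1,3,4-triol (pentaol)
Conditions: LiAlH4, THF, 0 °C → reflux
Reagents that add atoms: none
Why: LiAlH4 reduces the lactone and the acid to the two primary alcohols and frees the benzylic C1' hydroxyl; ethers and tertiary alcohols are unaffected and no stereocentre is touched.

Step 21
Reactants: 29 pentaol
Product: 30 triacetate of 29 (acetates on the C1' benzylic oxygen and on both CH2OH groups; both tertiary hydroxyls free)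
Conditions: Ac2O, pyridine, rt
Reagents that add atoms: acetic anhydride, CC(=O)OC(C)=O
Why: Acetylation of the two primary and the secondary benzylic hydroxyls (tertiary alcohols do not react without DMAP); this removes the oxygen nucleophiles that would trap the C1' cation as a tetrahydrofuran and turns the benzylic oxygen into a leaving group.

Step 22
Reactants: 30 triacetate
Product: 32 penta-O-benzyl ether of the target (1'S,2'S,3'S; 2S,3R,4S), via tetralin diacetate 31 (not isolated)
Conditions: BF3·OEt2, CH2Cl2, −78 → −40 °C; then K2CO3, MeOH, rt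
Reagents that add atoms: none
Why: Intramolecular Friedel–Crafts alkylation: BF3 ionises the benzylic acetate, and the cation, stabilised by the para-benzyloxy group of ring D, is attacked by C6 of the vanillyl ring (para to its methoxy group). A chair-like transition state with the ring D aryl and the C2' acetoxymethyl group equatorial should give the 1',2'-trans tetralin (C1' S). The ester leaving group should ionise well below the temperature at which the cyclic benzylic ether of ring C does, and methanolysis in the same pot removes the two remaining acetates.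

Step 23
Reactants: 32 penta-O-benzyl ether
Product: 33 target CNP0252244.1
Conditions: H2 (1 atm), Pd/C, EtOAc/MeOH, rt
Reagents that add atoms: none
Why: Hydrogenolysis of the four aryl benzyl ethers and the one alkyl benzyl ether over palladium under neutral conditions; the hindered, ring-bound C2–O1 bond should be much slower to cleave, and no acid or base meets the olivil-type unit.

## Compound list

1 | vanillin | COc1cc(C=O)ccc1O | starting material
2 | dehydrodivanillin (6,6'-dihydroxy-5,5'-dimethoxybiphenyl-3,3'-dicarbaldehyde) | COc1cc(C=O)cc(-c2cc(C=O)cc(OC)c2O)c1O | intermediate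
3 | 6,6'-bis(benzyloxy)-5,5'-dimethoxybiphenyl-3,3'-dicarbaldehyde | COc1cc(C=O)cc(-c2cc(C=O)cc(OC)c2OCc2ccccc2)c1OCc1ccccc1 | intermediate
4 | 6,6'-bis(benzyloxy)-3'-(1,3-dioxolan-2-yl)-5,5'-dimethoxybiphenyl-3-carbaldehyde | COc1cc(C=O)cc(-c2cc(C3OCCO3)cc(OC)c2OCc2ccccc2)c1OCc1ccccc1 | intermediate
5 | vinylmagnesium bromide | C=C[Mg]Br | starting material
6 | rac-1-[3'-(1,3-dioxolan-2-yl)-BP-3-yl]prop-2-en-1-ol | COc1cc(cc(-c2cc(C3OCCO3)cc(OC)c2OCc2ccccc2)c1OCc1ccccc1)C(O)C=C | intermediate
7 | (R)-[3'-(1,3-dioxolan-2-yl)-BP-3-yl][(2S)-oxiran-2-yl]methanol (erythro) | COc1cc(cc(-c2cc(C3OCCO3)cc(OC)c2OCc2ccccc2)c1OCc1ccccc1)[C@@H](O)[C@@H]1CO1 | intermediate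
8 | 5-bromo-2-methoxyphenol | COc1ccc(Br)cc1O | starting material
9 | 2-(benzyloxy)-4-bromo-1-methoxybenzene | COc1ccc(Br)cc1OCc1ccccc1 | intermediate
10 | propargyl alcohol | C#CCO | starting material
11 | 3-[3-(benzyloxy)-4-methoxyphenyl]prop-2-yn-1-ol | COc1ccc(C#CCO)cc1OCc1ccccc1 | intermediate
12 | 2-(benzyloxy)-4-(3-bromoprop-1-yn-1-yl)-1-methoxybenzene | COc1ccc(C#CCBr)cc1OCc1ccccc1 | intermediate
13 | epoxy propargyl ether, (R)-carbinol and (S)-oxirane, of 7 with 12 | COc1cc(cc(-c2cc(C3OCCO3)cc(OC)c2OCc2ccccc2)c1OCc1ccccc1)[C@@H](OCC#Cc1ccc(OC)c(OCc2ccccc2)c1)[C@@H]1CO1 | intermediate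
14 | [(2S,3R,4E)-4-{[3-(benzyloxy)-4-methoxyphenyl]methylidene}-2-[3'-(1,3-dioxolan-2-yl)-BP-3-yl]oxolan-3-yl]methanol (2,3-trans) | COc1cc(cc(-c2cc(C3OCCO3)cc(OC)c2OCc2ccccc2)c1OCc1ccccc1)[C@H]1OC/C(=C/c2ccc(OC)c(OCc3ccccc3)c2)[C@@H]1CO | intermediate
15 | O-benzyl ether of 14 at the C3 hydroxymethyl group | COc1cc(cc(-c2cc(C3OCCO3)cc(OC)c2OCc2ccccc2)c1OCc1ccccc1)[C@H]1OC/C(=C/c2ccc(OC)c(OCc3ccccc3)c2)[C@@H]1COCc1ccccc1 | intermediate
16 | spiro-epoxide of 15 at C4, not isolated (oxygen on the ring face opposite the C3 benzyloxymethyl group; oxirane aryl cis to C3) | COc1cc(cc(-c2cc(C3OCCO3)cc(OC)c2OCc2ccccc2)c1OCc1ccccc1)[C@H]1OC[C@@]2(O[C@H]2c2ccc(OC)c(OCc3ccccc3)c2)[C@@H]1COCc1ccccc1 | intermediate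
17 | (2S,3R,4S)-3-[(benzyloxy)methyl]-4-{[3-(benzyloxy)-4-methoxyphenyl]methyl}-2-[3'-(1,3-dioxolan-2-yl)-BP-3-yl]oxolan-4-ol | COc1cc(cc(-c2cc(C3OCCO3)cc(OC)c2OCc2ccccc2)c1OCc1ccccc1)[C@H]1OC[C@](O)(Cc2ccc(OC)c(OCc3ccccc3)c2)[C@@H]1COCc1ccccc1 | intermediate
18 | 3-(THF*)-BP-3'-carbaldehyde | COc1cc(cc(-c2cc(C=O)cc(OC)c2OCc2ccccc2)c1OCc1ccccc1)[C@H]1OC[C@](O)(Cc2ccc(OC)c(OCc3ccccc3)c2)[C@@H]1COCc1ccccc1 | intermediate
19 | (S)-4-benzyl-1,3-oxazolidin-2-one | O=C1OC[C@H](Cc2ccccc2)N1 | starting material
20 | methyl 4-chloro-4-oxobutanoate | COC(=O)CCC(Cl)=O | starting material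
21 | methyl 4-[(4S)-4-benzyl-2-oxo-1,3-oxazolidin-3-yl]-4-oxobutanoate | COC(=O)CCC(=O)N1[C@@H](Cc2ccccc2)COC1=O | intermediate
22 | (4S)-4-benzyl-3-[(2S,3S)-3-hydroxy-2-(2-methoxy-2-oxoethyl)-3-[3-(THF*)-BP-3'-yl]propanoyl]-1,3-oxazolidin-2-one (syn aldol, not isolated) | COc1cc(cc(-c2cc([C@@H](O)[C@@H](C(=O)N3[C@@H](Cc4ccccc4)COC3=O)CC(=O)OC)cc(OC)c2OCc2ccccc2)c1OCc1ccccc1)[C@H]1OC[C@](O)(Cc2ccc(OC)c(OCc3ccccc3)c2)[C@@H]1COCc1ccccc1 | intermediate
23 | (4S)-4-benzyl-3-{[(2S,3S)-5-oxo-2-[3-(THF*)-BP-3'-yl]oxolan-3-yl]carbonyl}-1,3-oxazolidin-2-one (trans lactone) | COc1cc(cc(-c2cc([C@H]3OC(=O)C[C@@H]3C(=O)N3[C@@H](Cc4ccccc4)COC3=O)cc(OC)c2OCc2ccccc2)c1OCc1ccccc1)[C@H]1OC[C@](O)(Cc2ccc(OC)c(OCc3ccccc3)c2)[C@@H]1COCc1ccccc1 | intermediate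
24 | (2S,3S)-5-oxo-2-[3-(THF*)-BP-3'-yl]oxolane-3-carboxylic acid (trans) | COc1cc(cc(-c2cc([C@H]3OC(=O)C[C@@H]3C(=O)O)cc(OC)c2OCc2ccccc2)c1OCc1ccccc1)[C@H]1OC[C@](O)(Cc2ccc(OC)c(OCc3ccccc3)c2)[C@@H]1COCc1ccccc1 | intermediate
25 | [4-(benzyloxy)-3-methoxyphenyl]methanol | COc1cc(CO)ccc1OCc1ccccc1 | starting material
26 | 1-(benzyloxy)-4-(bromomethyl)-2-methoxybenzene | COc1cc(CBr)ccc1OCc1ccccc1 | intermediate
27 | (2S,3S,4S)-4-{[4-(benzyloxy)-3-methoxyphenyl]methyl}-5-oxo-2-[3-(THF*)-BP-3'-yl]oxolane-3-carboxylic acid (all-trans) | COc1cc(cc(-c2cc([C@H]3OC(=O)[C@@H](Cc4ccc(OCc5ccccc5)c(OC)c4)[C@@H]3C(=O)O)cc(OC)c2OCc2ccccc2)c1OCc1ccccc1)[C@H]1OC[C@](O)(Cc2ccc(OC)c(OCc3ccccc3)c2)[C@@H]1COCc1ccccc1 | intermediate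
28 | (2S,3R,4S)-4-{[4-(benzyloxy)-3-methoxyphenyl]methyl}-4-hydroxy-5-oxo-2-[3-(THF*)-BP-3'-yl]oxolane-3-carboxylic acid (aryl trans to CO2H; OH trans and arylmethyl cis to CO2H) | COc1cc(cc(-c2cc([C@H]3OC(=O)[C@](O)(Cc4ccc(OCc5ccccc5)c(OC)c4)[C@@H]3C(=O)O)cc(OC)c2OCc2ccccc2)c1OCc1ccccc1)[C@H]1OC[C@](O)(Cc2ccc(OC)c(OCc3ccccc3)c2)[C@@H]1COCc1ccccc1 | intermediate
29 | (1S,2R,3S)-3-{[4-(benzyloxy)-3-methoxyphenyl]methyl}-2-(hydroxymethyl)-1-[3-(THF*)-BP-3'-yl]butane-1,3,4-triol | COc1cc(cc(-c2cc([C@@H](O)[C@@H](CO)[C@](O)(CO)Cc3ccc(OCc4ccccc4)c(OC)c3)cc(OC)c2OCc2ccccc2)c1OCc1ccccc1)[C@H]1OC[C@](O)(Cc2ccc(OC)c(OCc3ccccc3)c2)[C@@H]1COCc1ccccc1 | intermediate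
30 | triacetate of 29 (benzylic O1 and both primary oxygens acetylated) | COc1cc(cc(-c2cc([C@@H](OC(C)=O)[C@@H](COC(C)=O)[C@](O)(COC(C)=O)Cc3ccc(OCc4ccccc4)c(OC)c3)cc(OC)c2OCc2ccccc2)c1OCc1ccccc1)[C@H]1OC[C@](O)(Cc2ccc(OC)c(OCc3ccccc3)c2)[C@@H]1COCc1ccccc1 | intermediate
31 | (1'S,2'S,3'S)-tetralin with 2',3'-bis(acetoxymethyl), 3'-OH, 7'-OBn, 6'-OMe, 1'-[3-(THF*)-BP-3'-yl] (not isolated) | COc1cc(cc(-c2cc([C@H]3c4cc(OCc5ccccc5)c(OC)cc4C[C@@](O)(COC(C)=O)[C@@H]3COC(C)=O)cc(OC)c2OCc2ccccc2)c1OCc1ccccc1)[C@H]1OC[C@](O)(Cc2ccc(OC)c(OCc3ccccc3)c2)[C@@H]1COCc1ccccc1 | intermediate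
32 | penta-O-benzyl ether of the target (four phenolic, one on the C3 hydroxymethyl; 1'S,2'S,3'S; 2S,3R,4S) | COc1cc(cc(-c2cc([C@H]3c4cc(OCc5ccccc5)c(OC)cc4C[C@@](O)(CO)[C@@H]3CO)cc(OC)c2OCc2ccccc2)c1OCc1ccccc1)[C@H]1OC[C@](O)(Cc2ccc(OC)c(OCc3ccccc3)c2)[C@@H]1COCc1ccccc1 | intermediate
33 | CNP0252244.1 | COc1ccc(C[C@@]2(O)CO[C@H](c3cc(OC)c(O)c(-c4cc([C@H]5c6cc(O)c(OC)cc6C[C@@](O)(CO)[C@@H]5CO)cc(OC)c4O)c3)[C@H]2CO)cc1O | target

## Step count and uncertain steps

Total: 23 steps. Longest linear sequence: 18 steps (1, 2, 3, 4, 5, 9, 10, 11, 12, 13, 15, 16, 18, 19, 20, 21, 22, 23).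

Step 10 (key step). The most likely failure is reduction of the C3 radical by a second trivalent titanium before ring closure, followed by β-elimination of the titanium alkoxide (deoxygenation), because the reagent is present in excess and the closure onto a disubstituted alkyne is only moderately fast. The fallback sets out from 13 and returns at 14, and it generates the same radical without a metal reductant. The oxirane of 13 is opened at its terminal carbon with caesium pivalate (DMF, 80 °C) to the hydroxy pivalate F1. The secondary hydroxyl is converted with 1,1'-thiocarbonyldiimidazole into the imidazolylthiocarbonyl ester F2. Slow addition of Bu3SnH and AIBN in toluene at 80 °C then gives the C3 radical by C–O homolysis; it closes 5-exo-dig with the same trans preference to the cyclised pivalate F3, and LiAlH4 cleaves the ester to give 14.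

Step 22. The most likely failure is ionisation of the ring C benzylic ether by the Lewis acid and capture of that cation by the isovanillyl ring (ring switch on the wrong half), because both benzylic positions carry the same kind of aryl group and only the leaving group differs. The fallback sets out from 29 and returns at 31, which is methanolysed to 32 as in step 22. Only the two primary hydroxyls are acetylated (AcCl, 2,4,6-collidine, −78 °C) to the diacetate F4. The free benzylic alcohol is converted by MsCl and Et3N into the benzylic chloride F5. The cation is then generated by halide abstraction with AgOTf in the presence of 2,6-di-tert-butyl-4-methylpyridine, so that no Lewis or Brønsted acid able to activate an ether is present.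

Step 19. The most likely failures are incomplete enolisation of the hindered tertiary α-carbon next to a carboxylate, addition of the enolate to the sulfonylimine by-product, or insufficient facial selectivity. The fallback sets out from 24 and returns at 28; it reverses the order of bond formation at C3' (oxygen first, carbon second). The enolate of 24 is aminomethylated with dimethyl(methylidene)ammonium iodide to the Mannich base F6, which is quaternised with MeI and eliminated with NaHCO3 to the α-methylene lactone acid F7. Nucleophilic epoxidation (t-BuOOH, DBU) should close the oxirane on the face anti to the carboxylate, giving the spiro-epoxy lactone acid F8. Its CH2 terminus is opened at low temperature by the aryl Grignard reagent F9 (from commercial 4-bromo-1-(benzyloxy)-2-methoxybenzene and Mg) with catalytic CuI, the organometallic being used in excess because of the free acid.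

Step 9. The most likely failure is Payne-type migration of the epoxy alkoxide, followed by etherification at the wrong oxygen, because the alkoxide sits next to the oxirane. The fallback sets out from 6 and returns at 13. The resolution is run with L-(+)-DIPT past half conversion, and the unreacted (S)-allylic alcohol F10 is kept. It is etherified with 12 (NaH, THF) to the enyne ether F11, with no epoxide present at the alkoxide stage. The vinyl group is then epoxidised with buffered mCPBA, which gives 13 together with its oxirane epimer F12; both give the same radical in step 10.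

## Further compounds

F1 | step 10 | hydroxy pivalate from terminal opening of the oxirane of 13 | COc1cc(cc(-c2cc(C3OCCO3)cc(OC)c2OCc2ccccc2)c1OCc1ccccc1)[C@@H](OCC#Cc1ccc(OC)c(OCc2ccccc2)c1)[C@@H](O)COC(=O)C(C)(C)C
F2 | step 10 | imidazolylthiocarbonyl ester of F1 | COc1cc(cc(-c2cc(C3OCCO3)cc(OC)c2OCc2ccccc2)c1OCc1ccccc1)[C@@H](OCC#Cc1ccc(OC)c(OCc2ccccc2)c1)[C@@H](OC(=S)n1ccnc1)COC(=O)C(C)(C)C
F3 | step 10 | pivalate of 14 | COc1cc(cc(-c2cc(C3OCCO3)cc(OC)c2OCc2ccccc2)c1OCc1ccccc1)[C@H]1OC/C(=C/c2ccc(OC)c(OCc3ccccc3)c2)[C@@H]1COC(=O)C(C)(C)C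
F4 | step 22 | primary diacetate of 29 with free benzylic hydroxyl | COc1cc(cc(-c2cc([C@@H](O)[C@@H](COC(C)=O)[C@](O)(COC(C)=O)Cc3ccc(OCc4ccccc4)c(OC)c3)cc(OC)c2OCc2ccccc2)c1OCc1ccccc1)[C@H]1OC[C@](O)(Cc2ccc(OC)c(OCc3ccccc3)c2)[C@@H]1COCc1ccccc1
F5 | step 22 | benzylic chloride from F4 (both C1' epimers) | COc1cc(cc(-c2cc(C(Cl)[C@@H](COC(C)=O)[C@](O)(COC(C)=O)Cc3ccc(OCc4ccccc4)c(OC)c3)cc(OC)c2OCc2ccccc2)c1OCc1ccccc1)[C@H]1OC[C@](O)(Cc2ccc(OC)c(OCc3ccccc3)c2)[C@@H]1COCc1ccccc1
F6 | step 19 | 4-(dimethylaminomethyl) derivative of 24 (trans to the carboxyl) | COc1cc(cc(-c2cc([C@H]3OC(=O)[C@@H](CN(C)C)[C@@H]3C(=O)O)cc(OC)c2OCc2ccccc2)c1OCc1ccccc1)[C@H]1OC[C@](O)(Cc2ccc(OC)c(OCc3ccccc3)c2)[C@@H]1COCc1ccccc1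
F7 | step 19 | α-methylene lactone acid | COc1cc(cc(-c2cc([C@H]3OC(=O)C(=C)[C@@H]3C(=O)O)cc(OC)c2OCc2ccccc2)c1OCc1ccccc1)[C@H]1OC[C@](O)(Cc2ccc(OC)c(OCc3ccccc3)c2)[C@@H]1COCc1ccccc1
F8 | step 19 | spiro-epoxy lactone acid (oxirane oxygen anti to the carboxyl) | COc1cc(cc(-c2cc([C@H]3OC(=O)[C@]4(CO4)[C@@H]3C(=O)O)cc(OC)c2OCc2ccccc2)c1OCc1ccccc1)[C@H]1OC[C@](O)(Cc2ccc(OC)c(OCc3ccccc3)c2)[C@@H]1COCc1ccccc1
F9 | step 19 | [4-(benzyloxy)-3-methoxyphenyl]magnesium bromide | COc1cc([Mg]Br)ccc1OCc1ccccc1
F10 | step 9 | (S)-1-[3'-(1,3-dioxolan-2-yl)-BP-3-yl]prop-2-en-1-ol | COc1cc(cc(-c2cc(C3OCCO3)cc(OC)c2OCc2ccccc2)c1OCc1ccccc1)[C@@H](O)C=C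
F11 | step 9 | enyne ether of F10 with 12 | COc1cc(cc(-c2cc(C3OCCO3)cc(OC)c2OCc2ccccc2)c1OCc1ccccc1)[C@@H](OCC#Cc1ccc(OC)c(OCc2ccccc2)c1)C=C
F12 | step 9 | oxirane epimer of 13, (R)-carbinol and (R)-oxirane | COc1cc(cc(-c2cc(C3OCCO3)cc(OC)c2OCc2ccccc2)c1OCc1ccccc1)[C@@H](OCC#Cc1ccc(OC)c(OCc2ccccc2)c1)[C@H]1CO1
A1 | alternative 1 | target bis-pivalate (ring C phenol and isovanillyl phenol acylated) | COc1cc(cc(-c2cc([C@H]3OC[C@](O)(Cc4ccc(OC)c(OC(=O)C(C)(C)C)c4)[C@@H]3CO)cc(OC)c2OC(=O)C(C)(C)C)c1O)[C@H]1c2cc(O)c(OC)cc2C[C@@](O)(CO)[C@@H]1CO
A2 | alternative 1 | bis-tetrahydrofuran bis-pivalate | COc1cc(cc(-c2cc([C@H]3OC[C@](O)(Cc4ccc(OC)c(OC(=O)C(C)(C)C)c4)[C@@H]3CO)cc(OC)c2OC(=O)C(C)(C)C)c1O)[C@H]1OC[C@](O)(Cc2ccc(O)c(OC)c2)[C@@H]1CO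
A3 | alternative 2 | 1-aryltetralin 2,3-diester with C3' acetate | COc1cc(cc(-c2cc(C3OCCO3)cc(OC)c2OCc2ccccc2)c1OCc1ccccc1)[C@H]1c2cc(OCc3ccccc3)c(OC)cc2C[C@@](OC(C)=O)(C(=O)O[C@@H](C)C(=O)OC)[C@@H]1C(=O)O[C@@H](C)C(=O)OC
A4 | alternative 2 | 1-arylbenzocyclobutene (racemic at the ring carbon) | COc1cc(cc(-c2cc(C3OCCO3)cc(OC)c2OCc2ccccc2)c1OCc1ccccc1)C1Cc2cc(OC)c(OCc3ccccc3)cc12
A5 | alternative 2 | acetoxyfumarate bis[(S)-1-methoxy-1-oxopropan-2-yl] ester | CC(=O)O/C(=C\C(=O)O[C@@H](C)C(=O)OC)C(=O)O[C@@H](C)C(=O)OC
A6 | alternative 3 | target tri-O-benzyl ether (ring C phenol free) | COc1cc(cc(-c2cc([C@H]3OC[C@](O)(Cc4ccc(OC)c(OCc5ccccc5)c4)[C@@H]3CO)cc(OC)c2O)c1OCc1ccccc1)[C@H]1c2cc(OCc3ccccc3)c(OC)cc2C[C@@](O)(CO)[C@@H]1CO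
A7 | alternative 3 | open-chain ring C phenol (C2 as CH2; C5, C3 and C4 hydroxyls free) | COc1cc(cc(-c2cc(C[C@@H](CO)[C@](O)(CO)Cc3ccc(OC)c(OCc4ccccc4)c3)cc(OC)c2O)c1OCc1ccccc1)[C@H]1c2cc(OCc3ccccc3)c(OC)cc2C[C@@](O)(CO)[C@@H]1CO
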